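**Assumption (one line):** carotenoid numbering is used in names (keto half unprimed, ε half primed), and the (S,S)-TsDPEN ruthenium catalyst is taken to give (4S)-phorenol and the (R,R)-catalyst (4R)-phorenol (alkenyl group in the aryl role); if the sense is the reverse, the two catalysts are swapped.

## Retrosynthetic overview

1. Target ⇐ desilylation and C19 lauroylation ⇐ 19-O-silyl dienone ⇐ aldol addition/dehydration forming C9–C10 between the C9 lithium enolate of a C13 β-ring ketone and a C27 ε-polyenal.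
2. C13 ketone ⇐ hydroboration/oxidation of a ring diene ⇐ Suzuki coupling of the β-ring enol triflate (from (S)-phorenol by conjugate reduction/triflation) with a C4 alkenylboronate.
3. C27 aldehyde ⇐ two-carbon HWE extension of the C25 aldehyde ⇐ Wittig reaction of an ε-C15 phosphonium salt with the C10 dialdehyde.
4. ε-C15 unit ⇐ HWE on (3R,6R)-3-silyloxy-α-cyclocitral ⇐ [2,3]-Wittig–Still rearrangement ⇐ Wharton transposition of the trans-epoxide of (R)-phorenol.
5. No carbocycle is formed: both six-membered rings come from ketoisophorone (β-ring fragment first, then ε-ring fragment); the only ring made is the transient epoxide.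

## Route

Step 1
Reactants: 1 ketoisophorone (2,6,6-trimethylcyclohex-2-ene-1,4-dione)
Product: 2 (4S)-4-hydroxy-2,6,6-trimethylcyclohex-2-en-1-one [(S)-phorenol]
Conditions: Ru[(S,S)-TsNCH(Ph)CH(Ph)NH](p-cymene) (1 mol %), i-PrOH, 25 °C
Reagents that add atoms: none
Why: Noyori asymmetric transfer hydrogenation reduces only the unhindered C4 carbonyl (C1 is flanked by two fully substituted carbons), and the catalyst-controlled hydride delivery sets 4S, which becomes C3 (R) of the β ring.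

Step 2
Reactants: 2 (S)-phorenol
Product: 3 (4S)-4-[(tert-butyldimethylsilyl)oxy]-2,6,6-trimethylcyclohex-2-en-1-one
Conditions: TBSCl, imidazole, DMF, rt
Reagents that add atoms: tert-butyldimethylsilyl chloride, CC(C)(C)[Si](C)(C)Cl
Why: Standard silylation of a secondary alcohol; the stereocentre is untouched.

Step 3
Reactants: 3 TBS-protected (S)-phorenol
Product: 5 (4R)-4-[(tert-butyldimethylsilyl)oxy]-2,6,6-trimethylcyclohex-1-en-1-yl trifluoromethanesulfonate, via lithium enolate 4 (not isolated)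
Conditions: LiBH(s-Bu)3 (1.1 equiv), THF, −78 °C; then PhNTf2 (1.2 equiv), −78 °C → rt
Reagents that add atoms: N-phenylbis(trifluoromethanesulfonimide), O=S(=O)(N(c1ccccc1)S(=O)(=O)C(F)(F)F)C(F)(F)F
Why: Conjugate reduction with enolate trapping: 1,4-hydride addition (1,2-attack is blocked at the neopentyl carbonyl) gives the tetrasubstituted enolate regiospecifically, which is O-triflated.

Step 4
Reactants: 6 but-3-yn-1-ol
Product: 7 (but-3-yn-1-yloxy)triethylsilane
Conditions: Et3SiCl, imidazole, CH2Cl2, 0 °C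
Reagents that add atoms: chlorotriethylsilane, CC[Si](CC)(CC)Cl
Why: Standard silylation; the primary TES ether is chosen so that C19–O can later be freed in the presence of the secondary silyl ethers.

Step 5
Reactants: 7 (but-3-yn-1-yloxy)triethylsilane
Product: 8 triethyl{[(3E)-4-(4,4,5,5-tetramethyl-1,3,2-dioxaborolan-2-yl)but-3-en-1-yl]oxy}silane
Conditions: pinacolborane (1.1 equiv), Cp2Zr(H)Cl (5 mol %), Et3N (10 mol %), neat, 60 °C
Reagents that add atoms: pinacolborane, CC1(C)OBOC1(C)C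
Why: Zirconium-catalysed syn hydroboration of a terminal alkyne gives the E-alkenylboronate with boron at the terminal carbon.

Step 6
Reactants: 5 β-ring enol triflate; 8 alkenylboronate (1.3 equiv)
Product: 9 tert-butyldimethyl{[(1R)-3,5,5-trimethyl-4-[(1E)-4-(triethylsilyloxy)but-1-en-1-yl]cyclohex-3-en-1-yl]oxy}silane
Conditions: Pd(OAc)2 (5 mol %), SPhos (10 mol %), K3PO4 (3 equiv), THF/H2O 10:1, 50 °C
Reagents that add atoms: none
Why: Suzuki–Miyaura coupling; the bulky biarylphosphine handles the tetrasubstituted triflate and attaches C7–C8–C9–C19 to the ring.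

Step 7
Reactants: 9 ring diene
Product: 11 1-[(4R)-4-[(tert-butyldimethylsilyl)oxy]-2,6,6-trimethylcyclohex-1-en-1-yl]-4-[(triethylsilyl)oxy]butan-2-ol (C2 epimers), via 9-BBN alkylborane 10 (not isolated)
Conditions: 9-BBN (1.5 equiv), THF, 0 → 50 °C; then 3 M NaOH, 30 % H2O2, 0 °C
Reagents that add atoms: hydrogen peroxide, OO
Why: Hydroboration–oxidation: 9-BBN adds only to the disubstituted alkene with boron at C8, remote from the hindered ring (the tetrasubstituted ring alkene is inert); the new carbinol centre is uncontrolled and is removed in step 8.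

Step 8
Reactants: 11 C8 alcohol
Product: 12 1-[(4R)-4-[(tert-butyldimethylsilyl)oxy]-2,6,6-trimethylcyclohex-1-en-1-yl]-4-[(triethylsilyl)oxy]butan-2-one (C13 ketone, carbons C7–C8–C9–C19)
Conditions: Dess–Martin periodinane (1.3 equiv), pyridine (4 equiv), CH2Cl2, 0 °C → rt
Reagents that add atoms: none
Why: Buffered Dess–Martin oxidation gives the β,γ-unsaturated ketone without moving the ring alkene into conjugation.

Step 9
Reactants: 1 ketoisophorone
Product: 13 (4R)-4-hydroxy-2,6,6-trimethylcyclohex-2-en-1-one [(R)-phorenol]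
Conditions: Ru[(R,R)-TsNCH(Ph)CH(Ph)NH](p-cymene) (1 mol %), i-PrOH, 25 °C
Reagents that add atoms: none
Why: The same asymmetric transfer hydrogenation with the enantiomeric catalyst sets 4R, which is C3′ (R) of the ε ring.

Step 10
Reactants: 13 (R)-phorenol
Product: 14 (4R)-2,6,6-trimethyl-4-[(triisopropylsilyl)oxy]cyclohex-2-en-1-one
Conditions: i-Pr3SiCl (1.3 equiv), imidazole (2.5 equiv), DMF, 40 °C
Reagents that add atoms: chlorotriisopropylsilane, CC(C)[Si](Cl)(C(C)C)C(C)C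
Why: Silylation; the bulky TIPS group is chosen because it does not migrate to the neighbouring alkoxide in step 13 and it reinforces the facial bias in step 11.

Step 11
Reactants: 14 TIPS-protected (R)-phorenol
Product: 15 (1S,5R,6S)-1,3,3-trimethyl-5-[(triisopropylsilyl)oxy]-7-oxabicyclo[4.1.0]heptan-2-one (epoxide anti to the silyloxy group)
Conditions: 30 % H2O2 (3 equiv), 2 M NaOH (0.3 equiv), MeOH, 0 °C → rt
Reagents that add atoms: hydrogen peroxide, OO
Why: Weitz–Scheffer nucleophilic epoxidation; hydroperoxide attacks the β-carbon anti to the adjacent bulky silyloxy group, giving the trans-epoxide.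

Step 12
Reactants: 15 trans-epoxy ketone
Product: 16 (1R,6R)-2,4,4-trimethyl-6-[(triisopropylsilyl)oxy]cyclohex-2-en-1-ol
Conditions: N2H4·H2O (3 equiv), AcOH (0.3 equiv), MeOH, 0 °C → rt
Reagents that add atoms: none
Why: Wharton transposition (hydrazone, epoxide opening, loss of N2); the C–O bond at the former β-carbon is not broken, so the new allylic alcohol stays trans to the silyloxy group.

Step 13
Reactants: 16 trans allylic alcohol
Product: 18 tributyl({[(1R,6R)-2,4,4-trimethyl-6-[(triisopropylsilyl)oxy]cyclohex-2-en-1-yl]oxy}methyl)stannane, via potassium alkoxide 17 (not isolated)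
Conditions: KH (1.5 equiv), 18-crown-6 (0.1 equiv), THF, 0 °C; then Bu3SnCH2I (1.3 equiv), 0 °C → rt
Reagents that add atoms: tributyl(iodomethyl)stannane, CCCC[Sn](CCCC)(CCCC)CI
Why: Williamson etherification; the iodomethyl carbon becomes C7′.

Step 14
Reactants: 18 stannylmethyl ether
Product: 20 {(1R,4R)-2,6,6-trimethyl-4-[(triisopropylsilyl)oxy]cyclohex-2-en-1-yl}methanol, via lithiomethyl ether 19 (not isolated)
Conditions: n-BuLi (1.5 equiv), THF, −78 → −40 °C; then H2O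
Reagents that add atoms: none
Why: Tin–lithium exchange then [2,3]-Wittig–Still rearrangement; the suprafacial shift delivers CH2OH to C6′ on the face of the breaking C–O bond, i.e. trans to the silyloxy group, setting C6′ (R) and moving the alkene to C4′=C5′.

Step 15
Reactants: 20 hydroxymethyl compound
Product: 21 (1R,4R)-2,6,6-trimethyl-4-[(triisopropylsilyl)oxy]cyclohex-2-ene-1-carbaldehyde
Conditions: Dess–Martin periodinane (1.3 equiv), pyridine (4 equiv), CH2Cl2, 0 °C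
Reagents that add atoms: none
Why: Non-basic Dess–Martin oxidation keeps the epimerisable α-stereocentre and the deconjugated alkene intact; the aldehyde is used at once.

Step 16
Reactants: 21 ε-ring aldehyde; 22 ethyl (2E)-4-(diethoxyphosphoryl)-3-methylbut-2-enoate (1.2 equiv)
Product: 24 ethyl (2E,4E)-3-methyl-5-{(1R,4R)-2,6,6-trimethyl-4-[(triisopropylsilyl)oxy]cyclohex-2-en-1-yl}penta-2,4-dienoate, via lithiated phosphonate 23 (not isolated)
Conditions: LiN(SiMe3)2 (1.15 equiv), THF, −78 °C; then 21, −78 → 0 °C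
Reagents that add atoms: none
Why: Vinylogous Horner–Wadsworth–Emmons olefination forms C7′=C8′ E-selectively; the weakly basic stabilised anion at low temperature spares the α-stereocentre.

Step 17
Reactants: 24 C15 ester
Product: 25 (2E,4E)-3-methyl-5-{(1R,4R)-2,6,6-trimethyl-4-[(triisopropylsilyl)oxy]cyclohex-2-en-1-yl}penta-2,4-dien-1-ol
Conditions: i-Bu2AlH (2.5 equiv), CH2Cl2, −78 °C; aq. potassium sodium tartrate
Reagents that add atoms: none
Why: Clean 1,2-reduction of the dienoate to the allylic alcohol.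

Step 18
Reactants: 25 C15 alcohol
Product: 27 [(2E,4E)-3-methyl-5-{(1R,4R)-2,6,6-trimethyl-4-[(triisopropylsilyl)oxy]cyclohex-2-en-1-yl}penta-2,4-dien-1-yl]triphenylphosphonium bromide, via allylic bromide 26 (not isolated)
Conditions: CBr4 (1.2 equiv), PPh3 (1.2 equiv), CH2Cl2, −20 °C; then PPh3 (1.3 equiv), rt
Reagents that add atoms: carbon tetrabromide, BrC(Br)(Br)Br; triphenylphosphine, c1ccc(cc1)P(c1ccccc1)c1ccccc1
Why: Appel bromination then quaternisation under neutral conditions, which avoids acid at the ionisable allylic C3′ silyl ether.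

Step 19
Reactants: 27 ε-C15 phosphonium bromide; 28 (2E,4E,6E)-2,7-dimethylocta-2,4,6-trienedial (2.5 equiv, excess recovered)
Product: 30 (2E,4E,6E,8E,10E,12E)-2,7,11-trimethyl-13-{(1R,4R)-2,6,6-trimethyl-4-[(triisopropylsilyl)oxy]cyclohex-2-en-1-yl}trideca-2,4,6,8,10,12-hexaenal (C25 aldehyde), via phosphonium ylide 29 (not isolated)
Conditions: NaOMe (1.05 equiv), CH2Cl2/MeOH, −10 °C → rt; then I2 (1 mol %), CH2Cl2, daylight
Reagents that add atoms: none
Why: Wittig olefination forms C11′=C12′; excess dialdehyde ensures mono-olefination and iodine-catalysed equilibration converts the Z isomer to all-E.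

Step 20
Reactants: 30 C25 aldehyde; 31 diethyl {2-[methoxy(methyl)amino]-2-oxoethyl}phosphonate (1.3 equiv)
Product: 33 (2E,4E,6E,8E,10E,12E,14E)-N-methoxy-N,4,9,13-tetramethyl-15-{(1R,4R)-2,6,6-trimethyl-4-[(triisopropylsilyl)oxy]cyclohex-2-en-1-yl}pentadeca-2,4,6,8,10,12,14-heptaenamide, via sodiated phosphonate 32 (not isolated)
Conditions: NaH (1.25 equiv), THF, 0 °C → rt
Reagents that add atoms: none
Why: E-selective Horner–Wadsworth–Emmons two-carbon extension (C10, C11); the amide product cannot be homologated a second time.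

Step 21
Reactants: 33 C27 Weinreb amide
Product: 34 (2E,4E,6E,8E,10E,12E,14E)-4,9,13-trimethyl-15-{(1R,4R)-2,6,6-trimethyl-4-[(triisopropylsilyl)oxy]cyclohex-2-en-1-yl}pentadeca-2,4,6,8,10,12,14-heptaenal (C27 aldehyde)
Conditions: i-Bu2AlH (1.5 equiv), THF, −78 °C; aq. potassium sodium tartrate
Reagents that add atoms: none
Why: Weinreb amide reduction stops at the aldehyde through the chelated tetrahedral intermediate.

Step 22
Reactants: 12 C13 ketone (1.3 equiv); 34 C27 aldehyde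
Product: 36 (3R,3′R,6′R)-3-[(tert-butyldimethylsilyl)oxy]-10-hydroxy-3′-[(triisopropylsilyl)oxy]-19-[(triethylsilyl)oxy]-7,8,9,10-tetrahydro-β,ε-caroten-8-one (C9/C10 diastereomers), via lithium enolate 35 (not isolated)
Conditions: LiN(i-Pr)2 (1.25 equiv), THF, −78 °C, 45 min; then 34, −78 °C, 1 h; AcOH (2 equiv) in THF, −78 °C
Reagents that add atoms: none
Why: Crossed aldol addition forming C9–C10: kinetic deprotonation occurs at the unhindered C9 methylene (C7 is shielded by the trimethylcyclohexenyl group), the β-silyloxy enolate does not eliminate at −78 °C, and it adds 1,2 to the polyenal; the two new stereocentres are uncontrolled and are removed in step 23.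

Step 23
Reactants: 36 aldol adduct
Product: 38 (3R,3′R,6′R)-3-[(tert-butyldimethylsilyl)oxy]-3′-[(triisopropylsilyl)oxy]-19-[(triethylsilyl)oxy]-7,8-dihydro-β,ε-caroten-8-one (C8 carbonyl trans to C11), via C10 mesylate 37 (not isolated)
Conditions: MsCl (1.5 equiv), Et3N (5 equiv), CH2Cl2, −20 °C → rt
Reagents that add atoms: none
Why: Mesylation and E1cB elimination through the C9 enolate (mesylate, not silyloxide, is the leaving group) gives the thermodynamically preferred enone geometry, completing the aldol condensation.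

Step 24
Reactants: 38 19-O-TES dienone
Product: 39 (3R,3′R,6′R)-3-[(tert-butyldimethylsilyl)oxy]-19-hydroxy-3′-[(triisopropylsilyl)oxy]-7,8-dihydro-β,ε-caroten-8-one
Conditions: pyridinium p-toluenesulfonate (0.2 equiv), MeOH/CH2Cl2 1:1, 0 °C
Reagents that add atoms: none
Why: Mild acid-catalysed methanolysis removes the primary TES ether far faster than the secondary TBS and TIPS ethers.

Step 25
Reactants: 39 19-alcohol; 40 dodecanoyl chloride (1.3 equiv)
Product: 41 (3R,3′R,6′R)-3-[(tert-butyldimethylsilyl)oxy]-8-oxo-3′-[(triisopropylsilyl)oxy]-7,8-dihydro-β,ε-caroten-19-yl dodecanoate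
Conditions: pyridine (3 equiv), DMAP (0.1 equiv), CH2Cl2, 0 °C
Reagents that add atoms: none
Why: Acylation of the only free hydroxyl, so no selectivity question arises.

Step 26
Reactants: 41 bis-silyl laurate
Product: 42 (3R,3′R,6′R)-3,3′-dihydroxy-8-oxo-7,8-dihydro-β,ε-caroten-19-yl dodecanoate (target, CNP0415583.1)
Conditions: n-Bu4NF (5 equiv), AcOH (5 equiv), THF, 0 °C → rt, dark, argon
Reagents that add atoms: none
Why: Acetic acid-buffered fluoride desilylation removes TBS and TIPS without cleaving the laurate or ionising the allylic C3′ alcohol.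

## Compound list

1 | 2,6,6-trimethylcyclohex-2-ene-1,4-dione (ketoisophorone) | O=C1C(C)=CC(=O)CC1(C)C | starting material
2 | (4S)-4-hydroxy-2,6,6-trimethylcyclohex-2-en-1-one | O=C1C(C)=C[C@@H](O)CC1(C)C | intermediate
3 | (4S)-4-[(tert-butyldimethylsilyl)oxy]-2,6,6-trimethylcyclohex-2-en-1-one | O=C1C(C)=C[C@@H](O[Si](C)(C)C(C)(C)C)CC1(C)C | intermediate
4 | lithium (4R)-4-[(tert-butyldimethylsilyl)oxy]-2,6,6-trimethylcyclohex-1-en-1-olate | [Li]OC1=C(C)C[C@@H](O[Si](C)(C)C(C)(C)C)CC1(C)C | intermediate (not isolated)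
5 | (4R)-4-[(tert-butyldimethylsilyl)oxy]-2,6,6-trimethylcyclohex-1-en-1-yl trifluoromethanesulfonate | O=S(=O)(OC1=C(C)C[C@@H](O[Si](C)(C)C(C)(C)C)CC1(C)C)C(F)(F)F | intermediate
6 | but-3-yn-1-ol | C#CCCO | starting material
7 | (but-3-yn-1-yloxy)triethylsilane | C#CCCO[Si](CC)(CC)CC | intermediate
8 | triethyl{[(3E)-4-(4,4,5,5-tetramethyl-1,3,2-dioxaborolan-2-yl)but-3-en-1-yl]oxy}silane | CC[Si](CC)(CC)OCC/C=C/B1OC(C)(C)C(C)(C)O1 | intermediate
9 | tert-butyldimethyl{[(1R)-3,5,5-trimethyl-4-[(1E)-4-(triethylsilyloxy)but-1-en-1-yl]cyclohex-3-en-1-yl]oxy}silane | CC[Si](CC)(CC)OCC/C=C/C1=C(C)C[C@@H](O[Si](C)(C)C(C)(C)C)CC1(C)C | intermediate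
10 | 9-{1-[(4R)-4-[(tert-butyldimethylsilyl)oxy]-2,6,6-trimethylcyclohex-1-en-1-yl]-4-(triethylsilyloxy)butan-2-yl}-9-borabicyclo[3.3.1]nonane | CC[Si](CC)(CC)OCCC(CC1=C(C)C[C@@H](O[Si](C)(C)C(C)(C)C)CC1(C)C)B1C2CCCC1CCC2 | intermediate (not isolated)
11 | 1-[(4R)-4-[(tert-butyldimethylsilyl)oxy]-2,6,6-trimethylcyclohex-1-en-1-yl]-4-[(triethylsilyl)oxy]butan-2-ol (C2 epimers) | CC[Si](CC)(CC)OCCC(O)CC1=C(C)C[C@@H](O[Si](C)(C)C(C)(C)C)CC1(C)C | intermediate
12 | 1-[(4R)-4-[(tert-butyldimethylsilyl)oxy]-2,6,6-trimethylcyclohex-1-en-1-yl]-4-[(triethylsilyl)oxy]butan-2-one | CC[Si](CC)(CC)OCCC(=O)CC1=C(C)C[C@@H](O[Si](C)(C)C(C)(C)C)CC1(C)C | intermediate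
13 | (4R)-4-hydroxy-2,6,6-trimethylcyclohex-2-en-1-one | O=C1C(C)=C[C@H](O)CC1(C)C | intermediate
14 | (4R)-2,6,6-trimethyl-4-[(triisopropylsilyl)oxy]cyclohex-2-en-1-one | O=C1C(C)=C[C@H](O[Si](C(C)C)(C(C)C)C(C)C)CC1(C)C | intermediate
15 | (1S,5R,6S)-1,3,3-trimethyl-5-[(triisopropylsilyl)oxy]-7-oxabicyclo[4.1.0]heptan-2-one | O=C1[C@@]2(C)O[C@H]2[C@H](O[Si](C(C)C)(C(C)C)C(C)C)CC1(C)C | intermediate
16 | (1R,6R)-2,4,4-trimethyl-6-[(triisopropylsilyl)oxy]cyclohex-2-en-1-ol | C1=C(C)[C@@H](O)[C@H](O[Si](C(C)C)(C(C)C)C(C)C)CC1(C)C | intermediate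
17 | potassium (1R,6R)-2,4,4-trimethyl-6-[(triisopropylsilyl)oxy]cyclohex-2-en-1-olate | [K+].C1=C(C)[C@@H]([O-])[C@H](O[Si](C(C)C)(C(C)C)C(C)C)CC1(C)C | intermediate (not isolated)
18 | tributyl({[(1R,6R)-2,4,4-trimethyl-6-[(triisopropylsilyl)oxy]cyclohex-2-en-1-yl]oxy}methyl)stannane | C1=C(C)[C@@H](OC[Sn](CCCC)(CCCC)CCCC)[C@H](O[Si](C(C)C)(C(C)C)C(C)C)CC1(C)C | intermediate
19 | ({[(1R,6R)-2,4,4-trimethyl-6-[(triisopropylsilyl)oxy]cyclohex-2-en-1-yl]oxy}methyl)lithium | C1=C(C)[C@@H](OC[Li])[C@H](O[Si](C(C)C)(C(C)C)C(C)C)CC1(C)C | intermediate (not isolated)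
20 | {(1R,4R)-2,6,6-trimethyl-4-[(triisopropylsilyl)oxy]cyclohex-2-en-1-yl}methanol | OC[C@H]1C(C)=C[C@H](O[Si](C(C)C)(C(C)C)C(C)C)CC1(C)C | intermediate
21 | (1R,4R)-2,6,6-trimethyl-4-[(triisopropylsilyl)oxy]cyclohex-2-ene-1-carbaldehyde | O=C[C@H]1C(C)=C[C@H](O[Si](C(C)C)(C(C)C)C(C)C)CC1(C)C | intermediate
22 | ethyl (2E)-4-(diethoxyphosphoryl)-3-methylbut-2-enoate | CCOC(=O)/C=C(\C)CP(=O)(OCC)OCC | starting material
23 | lithium salt of the C4 carbanion of 22 | [Li+].CCOC(=O)C=C(C)[CH-]P(=O)(OCC)OCC | intermediate (not isolated)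
24 | ethyl (2E,4E)-3-methyl-5-{(1R,4R)-2,6,6-trimethyl-4-[(triisopropylsilyl)oxy]cyclohex-2-en-1-yl}penta-2,4-dienoate | CCOC(=O)/C=C(C)/C=C/[C@H]1C(C)=C[C@H](O[Si](C(C)C)(C(C)C)C(C)C)CC1(C)C | intermediate
25 | (2E,4E)-3-methyl-5-{(1R,4R)-2,6,6-trimethyl-4-[(triisopropylsilyl)oxy]cyclohex-2-en-1-yl}penta-2,4-dien-1-ol | OC/C=C(C)/C=C/[C@H]1C(C)=C[C@H](O[Si](C(C)C)(C(C)C)C(C)C)CC1(C)C | intermediate
26 | (2E,4E)-1-bromo-3-methyl-5-{(1R,4R)-2,6,6-trimethyl-4-[(triisopropylsilyl)oxy]cyclohex-2-en-1-yl}penta-2,4-diene | BrC/C=C(C)/C=C/[C@H]1C(C)=C[C@H](O[Si](C(C)C)(C(C)C)C(C)C)CC1(C)C | intermediate (not isolated)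
27 | [(2E,4E)-3-methyl-5-{(1R,4R)-2,6,6-trimethyl-4-[(triisopropylsilyl)oxy]cyclohex-2-en-1-yl}penta-2,4-dien-1-yl]triphenylphosphonium bromide | [Br-].c1ccccc1[P+](c1ccccc1)(c1ccccc1)C/C=C(C)/C=C/[C@H]1C(C)=C[C@H](O[Si](C(C)C)(C(C)C)C(C)C)CC1(C)C | intermediate
28 | (2E,4E,6E)-2,7-dimethylocta-2,4,6-trienedial | O=C/C(C)=C/C=C/C=C(C)/C=O | starting material
29 | ylide of 27 (triphenylphosphoranylidene at C1 of the pentadienyl chain) | c1ccccc1P(c1ccccc1)(c1ccccc1)=C/C=C(C)/C=C/[C@H]1C(C)=C[C@H](O[Si](C(C)C)(C(C)C)C(C)C)CC1(C)C | intermediate (not isolated)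
30 | (2E,4E,6E,8E,10E,12E)-2,7,11-trimethyl-13-{(1R,4R)-2,6,6-trimethyl-4-[(triisopropylsilyl)oxy]cyclohex-2-en-1-yl}trideca-2,4,6,8,10,12-hexaenal | O=C/C(C)=C/C=C/C=C(C)/C=C/C=C(C)/C=C/[C@H]1C(C)=C[C@H](O[Si](C(C)C)(C(C)C)C(C)C)CC1(C)C | intermediate
31 | diethyl {2-[methoxy(methyl)amino]-2-oxoethyl}phosphonate | CCOP(=O)(OCC)CC(=O)N(C)OC | starting material
32 | sodium salt of the α-carbanion of 31 | [Na+].CCOP(=O)(OCC)[CH-]C(=O)N(C)OC | intermediate (not isolated)
33 | (2E,4E,6E,8E,10E,12E,14E)-N-methoxy-N,4,9,13-tetramethyl-15-{(1R,4R)-2,6,6-trimethyl-4-[(triisopropylsilyl)oxy]cyclohex-2-en-1-yl}pentadeca-2,4,6,8,10,12,14-heptaenamide | CON(C)C(=O)/C=C/C(C)=C/C=C/C=C(C)/C=C/C=C(C)/C=C/[C@H]1C(C)=C[C@H](O[Si](C(C)C)(C(C)C)C(C)C)CC1(C)C | intermediate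
34 | (2E,4E,6E,8E,10E,12E,14E)-4,9,13-trimethyl-15-{(1R,4R)-2,6,6-trimethyl-4-[(triisopropylsilyl)oxy]cyclohex-2-en-1-yl}pentadeca-2,4,6,8,10,12,14-heptaenal | O=C/C=C/C(C)=C/C=C/C=C(C)/C=C/C=C(C)/C=C/[C@H]1C(C)=C[C@H](O[Si](C(C)C)(C(C)C)C(C)C)CC1(C)C | intermediate
35 | lithium C8–C9 enolate of 12 | [Li]OC(=CCO[Si](CC)(CC)CC)CC1=C(C)C[C@@H](O[Si](C)(C)C(C)(C)C)CC1(C)C | intermediate (not isolated)
36 | (3R,3′R,6′R)-3-[(tert-butyldimethylsilyl)oxy]-10-hydroxy-3′-[(triisopropylsilyl)oxy]-19-[(triethylsilyl)oxy]-7,8,9,10-tetrahydro-β,ε-caroten-8-one (C9/C10 diastereomers) | CC[Si](CC)(CC)OCC(C(O)/C=C/C(C)=C/C=C/C=C(C)/C=C/C=C(C)/C=C/[C@H]1C(C)=C[C@H](O[Si](C(C)C)(C(C)C)C(C)C)CC1(C)C)C(=O)CC1=C(C)C[C@@H](O[Si](C)(C)C(C)(C)C)CC1(C)C | intermediate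
37 | C10 methanesulfonate of 36 | CC[Si](CC)(CC)OCC(C(OS(C)(=O)=O)/C=C/C(C)=C/C=C/C=C(C)/C=C/C=C(C)/C=C/[C@H]1C(C)=C[C@H](O[Si](C(C)C)(C(C)C)C(C)C)CC1(C)C)C(=O)CC1=C(C)C[C@@H](O[Si](C)(C)C(C)(C)C)CC1(C)C | intermediate (not isolated)
38 | (3R,3′R,6′R)-3-[(tert-butyldimethylsilyl)oxy]-3′-[(triisopropylsilyl)oxy]-19-[(triethylsilyl)oxy]-7,8-dihydro-β,ε-caroten-8-one | CC[Si](CC)(CC)OC\C(=C/C=C/C(C)=C/C=C/C=C(C)/C=C/C=C(C)/C=C/[C@H]1C(C)=C[C@H](O[Si](C(C)C)(C(C)C)C(C)C)CC1(C)C)C(=O)CC1=C(C)C[C@@H](O[Si](C)(C)C(C)(C)C)CC1(C)C | intermediate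
39 | (3R,3′R,6′R)-3-[(tert-butyldimethylsilyl)oxy]-19-hydroxy-3′-[(triisopropylsilyl)oxy]-7,8-dihydro-β,ε-caroten-8-one | OC\C(=C/C=C/C(C)=C/C=C/C=C(C)/C=C/C=C(C)/C=C/[C@H]1C(C)=C[C@H](O[Si](C(C)C)(C(C)C)C(C)C)CC1(C)C)C(=O)CC1=C(C)C[C@@H](O[Si](C)(C)C(C)(C)C)CC1(C)C | intermediate
40 | dodecanoyl chloride | CCCCCCCCCCCC(=O)Cl | starting material
41 | (3R,3′R,6′R)-3-[(tert-butyldimethylsilyl)oxy]-8-oxo-3′-[(triisopropylsilyl)oxy]-7,8-dihydro-β,ε-caroten-19-yl dodecanoate | CCCCCCCCCCCC(=O)OC\C(=C/C=C/C(C)=C/C=C/C=C(C)/C=C/C=C(C)/C=C/[C@H]1C(C)=C[C@H](O[Si](C(C)C)(C(C)C)C(C)C)CC1(C)C)C(=O)CC1=C(C)C[C@@H](O[Si](C)(C)C(C)(C)C)CC1(C)C | intermediate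
42 | (3R,3′R,6′R)-3,3′-dihydroxy-8-oxo-7,8-dihydro-β,ε-caroten-19-yl dodecanoate | CCCCCCCCCCCC(=O)OC\C(=C/C=C/C(C)=C/C=C/C=C(C)/C=C/C=C(C)/C=C/[C@H]1C(C)=C[C@H](O)CC1(C)C)C(=O)CC1=C(C)C[C@@H](O)CC1(C)C | target

## Step count and risks

Total steps: 26. Longest linear sequence: 18 steps (steps 9–26, from ketoisophorone through the ε-ring fragment).

**Step 12 (Wharton transposition).** The ketone of 15 is flanked by two fully substituted carbons, so hydrazone formation may stall or hydrazine may open the epoxide. The fallback sets out from 15. NaBH4 in MeOH at 0 °C reduces the ketone to 1,3,3-trimethyl-5-[(triisopropylsilyl)oxy]-7-oxabicyclo[4.1.0]heptan-2-ol F1. MsCl/Et3N/DMAP converts it into the epoxy mesylate 1,3,3-trimethyl-5-[(triisopropylsilyl)oxy]-7-oxabicyclo[4.1.0]heptan-2-yl methanesulfonate F2. Electron-transfer reduction with NaC10H8 (sodium naphthalenide) in THF at −78 °C cleaves the C–OMs bond, and the resulting carbanion opens the epoxide. The C–O bond at the carbinol carbon is never broken, so the alcohol stays trans to the silyloxy group, and the route is rejoined at 16.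

**Step 16 (HWE on the α-branched aldehyde).** Aldehyde 21 can epimerise at C6′ or slip into conjugation (and then lose the silyloxy group) in the presence of the phosphonate anion. The fallback sets out from 21. Neutral Wittig olefination with Ph3P=CHCOCH3 in toluene at 90 °C gives (3E)-4-{(1R,4R)-2,6,6-trimethyl-4-[(triisopropylsilyl)oxy]cyclohex-2-en-1-yl}but-3-en-2-one F3, which no longer has an aldehyde α-hydrogen. HWE olefination of this ketone with triethyl phosphonoacetate and NaH (THF, 50 °C), followed by separation or iodine equilibration of the 2Z isomer, rejoins the route at 24.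

**Step 22 (key aldol).** The risks are competing enolisation at C7 and β-elimination of the silyloxide from the C9 enolate. The fallback sets out from 12 and generates the C9 enolate regiospecifically by conjugate addition instead of deprotonation. Pyridinium p-toluenesulfonate in MeOH gives 1-[(4R)-4-[(tert-butyldimethylsilyl)oxy]-2,6,6-trimethylcyclohex-1-en-1-yl]-4-hydroxybutan-2-one F4. MsCl/Et3N eliminates it to the vinyl ketone 1-[(4R)-4-[(tert-butyldimethylsilyl)oxy]-2,6,6-trimethylcyclohex-1-en-1-yl]but-3-en-2-one F5. Et2AlI (CH2Cl2, −78 → 0 °C) adds iodide to C19 and the resulting aluminium enolate adds to 34, giving the 19-iodo-10-hydroxy aldol (iodo analogue of 36) F6. Et3N removes HI to give the α-methylene β-hydroxy ketone 3-[(tert-butyldimethylsilyl)oxy]-10-hydroxy-9-methylidene-3′-[(triisopropylsilyl)oxy]-19-nor-7,8,9,10-tetrahydro-β,ε-caroten-8-one (C19 now the methylidene carbon) F7. Mitsunobu esterification with dodecanoic acid (PPh3, diisopropyl azodicarboxylate) proceeds with allylic transposition to the conjugated primary laurate and rejoins the route at 41, bypassing steps 23–25.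

## Further compounds

F1 | step 12 | 1,3,3-trimethyl-5-[(triisopropylsilyl)oxy]-7-oxabicyclo[4.1.0]heptan-2-ol (epoxide anti to silyloxy, C2 epimers) | OC1[C@@]2(C)O[C@H]2[C@H](O[Si](C(C)C)(C(C)C)C(C)C)CC1(C)C
F2 | step 12 | 1,3,3-trimethyl-5-[(triisopropylsilyl)oxy]-7-oxabicyclo[4.1.0]heptan-2-yl methanesulfonate | CS(=O)(=O)OC1[C@@]2(C)O[C@H]2[C@H](O[Si](C(C)C)(C(C)C)C(C)C)CC1(C)C
F3 | step 16 | (3E)-4-{(1R,4R)-2,6,6-trimethyl-4-[(triisopropylsilyl)oxy]cyclohex-2-en-1-yl}but-3-en-2-one | CC(=O)/C=C/[C@H]1C(C)=C[C@H](O[Si](C(C)C)(C(C)C)C(C)C)CC1(C)C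
F4 | step 22 | 1-[(4R)-4-[(tert-butyldimethylsilyl)oxy]-2,6,6-trimethylcyclohex-1-en-1-yl]-4-hydroxybutan-2-one | OCCC(=O)CC1=C(C)C[C@@H](O[Si](C)(C)C(C)(C)C)CC1(C)C
F5 | step 22 | 1-[(4R)-4-[(tert-butyldimethylsilyl)oxy]-2,6,6-trimethylcyclohex-1-en-1-yl]but-3-en-2-one | C=CC(=O)CC1=C(C)C[C@@H](O[Si](C)(C)C(C)(C)C)CC1(C)C
F6 | step 22 | 19-iodo-10-hydroxy aldol (iodo analogue of 36, C9/C10 diastereomers) | ICC(C(O)/C=C/C(C)=C/C=C/C=C(C)/C=C/C=C(C)/C=C/[C@H]1C(C)=C[C@H](O[Si](C(C)C)(C(C)C)C(C)C)CC1(C)C)C(=O)CC1=C(C)C[C@@H](O[Si](C)(C)C(C)(C)C)CC1(C)C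
F7 | step 22 | 3-[(tert-butyldimethylsilyl)oxy]-10-hydroxy-9-methylidene-3′-[(triisopropylsilyl)oxy]-19-nor-7,8,9,10-tetrahydro-β,ε-caroten-8-one (C10 epimers) | C=C(C(O)/C=C/C(C)=C/C=C/C=C(C)/C=C/C=C(C)/C=C/[C@H]1C(C)=C[C@H](O[Si](C(C)C)(C(C)C)C(C)C)CC1(C)C)C(=O)CC1=C(C)C[C@@H](O[Si](C)(C)C(C)(C)C)CC1(C)C
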